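**Retrosynthetic overview**

1. The pentamer A–CH2–B–CH2–C–CH2–D–CH2–E (A, E = butanoylfilicinic acid rings; B, C, D = butanoylphloroglucinol rings) is cut at the two methylene bridges on ring C into bis-Mannich base 12 (ring C) and two molecules of the A–B dimer 10 (D–E is the same piece by symmetry).
2. Ring A of 10 (C1 bears the butanoyl group, C2, C3 = CMe2, C4, C5 bears the CH2 bridge, C6 = the C=O between C1 and C5) is cut into three components: C5–C6 from dihydrocoumarin 5, C2–C3–C4 from dimethylmalonyl dichloride 6, and C1 with its butanoyl group from pentan-2-one 7; the bonds form in the order C4–C5, C1–C2, C1–C6.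
3. Enabling feature: the ring-B hydroxyl ortho to the A–B methylene lies five atoms from C6 of ring A (O–C(ar)–C(ar)–CH2–C5–C6), so C6 can be carried as a six-membered aryl lactone that makes C5 the only enolisable carbon and C6 an activated ester, while the quaternary C3 between C2 and C4 maps onto a non-enolisable malonyl unit; the lactone is a temporary ring that the key step itself opens.
4. Lactone 5 comes from phlorobutyrophenone 3 and acrylic acid; 3 comes from phloroglucinol and butanoyl chloride.
5. Ring order: aromatic rings B, C, D are bought as phloroglucinol; the temporary lactone ring is closed in step 2; rings A and E are closed last, both in step 3 (run once, product used twice); steps 4 and 5 close no ring.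

Key step: step 3

Remark: the target has no stereocentre, so no configuration has to be set; the β-triketone rings are written in the enol form of the target SMILES.
Remark: in step 2 the lactone is assumed to close on the hydroxyl that is not hydrogen-bonded to the butanoyl group (6-butanoyl isomer 5); the 8-butanoyl isomer would carry the same atoms into step 3 and open to the same dimer 10.

**Step 1**
Reactants: 1 benzene-1,3,5-triol (phloroglucinol); 2 butanoyl chloride
Product: 3 1-(2,4,6-trihydroxyphenyl)butan-1-one (phlorobutyrophenone)
Conditions: AlCl3 (3 equiv), PhNO2–CH2Cl2, 0 → 60 °C; aq. HCl work-up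
Reagents that add atoms: none
Why: Friedel–Crafts acylation of the electron-rich triol should stop after one acyl group because the first ketone deactivates and chelates the ring.

**Step 2**
Reactants: 3 1-(2,4,6-trihydroxyphenyl)butan-1-one; 4 prop-2-enoic acid (acrylic acid, 1.1 equiv)
Product: 5 6-butanoyl-5,7-dihydroxy-3,4-dihydro-2H-chromen-2-one
Conditions: Amberlyst-15 (sulfonic acid resin), toluene–1,4-dioxane, reflux, Dean–Stark trap
Reagents that add atoms: none
Why: Acid-catalysed conjugate hydroarylation of acrylic acid by the phloroglucinol ring (Friedel–Crafts-type Michael addition) followed by lactonisation with the neighbouring hydroxyl is the known route from phenols and α,β-unsaturated acids to 3,4-dihydrocoumarins, and the ring should react only once because the acyl and lactone groups deactivate it.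

**Step 3**
Reactants: 5 6-butanoyl-5,7-dihydroxy-3,4-dihydro-2H-chromen-2-one; 6 2,2-dimethylpropanedioyl dichloride (dimethylmalonyl dichloride); 7 pentan-2-one
Product: 10 2-butanoyl-6-[(3-butanoyl-2,4,6-trihydroxyphenyl)methyl]-3,5-dihydroxy-4,4-dimethylcyclohexa-2,5-dien-1-one (the A–B dimer), via acyl ketene acetal 8 (not isolated), via keto lactone 9 (not isolated)
Conditions: 5, LiN(SiMe3)2 (4.0 equiv), THF, −78 °C; inverse addition to 6 (1.05 equiv), THF, −78 °C; then CH2=C(OLi)CH2CH2CH3 [from 7 and LiN(iPr)2, 2.2 equiv each, THF, −78 °C], −78 → 0 °C; AcOH (3 equiv), 0 °C → rt; 1 M HCl wash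
Reagents that add atoms: none
Why: Proposed new method: the trilithium salt of 5 (two phenoxides and the lactone enolate, whose only enolisable carbon is C5 while the butanoyl ketone is shielded as a vinylogous carboxylate) should be C-acylated at C5 by one acid chloride of non-enolisable 6, and the second acid chloride should be taken up by the lactone enolate oxygen (6-exo-trig O-acylation) to give acyl ketene acetal 8. The kinetic methyl enolate of 7 should then open 8 at its anhydride-like carbonyl C2 (Claisen acylation), which forms C1–C2 and returns the aryl lactone as β-keto lactone 9. On buffering with AcOH the β-diketone carbon C1 of 9 should attack the aryl ester carbonyl C6 in a 6-exo-trig Claisen (Dieckmann-type) acyl transfer that expels the ring-B phenoxide and closes ring A through the C1–C6 bond, the same O-to-C acyl shift as in a Baker–Venkataraman rearrangement and in the chain-releasing Claisen cyclisation of acylphloroglucinol biosynthesis. The closest known reactions are the C-acylation of lithium polyanions of unprotected hydroxyaryl carbonyl compounds and of ester enolates with acid chlorides, the Effenberger annulation of enol derivatives with malonyl dichlorides and the base-mediated rearrangement of enol or aryl esters of 1,3-diketones to 2-acyl-1,3-diones, whereas their union in a [2+3+1] assembly of a cyclohexane-1,3,5-trione is new. No stereocentre is formed. The step needs the arylmethyl group on C5 and not on C1, which the lactone tether secures, C-acylation and not O-acylation at C6, which the stability of the vinylogous-acid product secures because O-acyl isomers can revert through the neighbouring phenoxide, and reaction of 7 at its methyl group, which kinetic deprotonation with LiN(iPr)2 at −78 °C secures.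

**Step 4**
Reactants: 3 1-(2,4,6-trihydroxyphenyl)butan-1-one; 11 N,N,N',N'-tetramethylmethanediamine (bis(dimethylamino)methane, 2.5 equiv)
Product: 12 1-{3,5-bis[(dimethylamino)methyl]-2,4,6-trihydroxyphenyl}butan-1-one
Conditions: EtOH, 0 °C → rt
Reagents that add atoms: none
Why: A phenolic Mannich reaction with a preformed aminal should aminomethylate both free ring carbons of the acylphloroglucinol without free formaldehyde, which avoids methylene-bis coupling.

**Step 5**
Reactants: 10 the A–B dimer (2.1 equiv); 12 1-{3,5-bis[(dimethylamino)methyl]-2,4,6-trihydroxyphenyl}butan-1-one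
Product: 13 the target CNP0188003.0
Conditions: 1,4-dioxane, 80 °C, N2 purge (removal of HNMe2)
Reagents that add atoms: none
Why: Thermal loss of HNMe2 from each ortho-hydroxybenzylamine of 12 should give an ortho-quinone methide on ring C that the single free ring carbon of ring B in 10 traps by Michael-type Friedel–Crafts alkylation (the biomimetic methylene bridging of acylphloroglucinols), while ring A has no free carbon.

**Compound list**

1 | benzene-1,3,5-triol (phloroglucinol) | Oc1cc(O)cc(O)c1 | starting material
2 | butanoyl chloride | CCCC(=O)Cl | starting material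
3 | 1-(2,4,6-trihydroxyphenyl)butan-1-one | CCCC(=O)c1c(O)cc(O)cc1O | intermediate
4 | prop-2-enoic acid (acrylic acid) | C=CC(=O)O | starting material
5 | 6-butanoyl-5,7-dihydroxy-3,4-dihydro-2H-chromen-2-one | CCCC(=O)c1c(O)cc2OC(=O)CCc2c1O | intermediate
6 | 2,2-dimethylpropanedioyl dichloride | CC(C)(C(=O)Cl)C(=O)Cl | starting material
7 | pentan-2-one | CCCC(C)=O | starting material
8 | 7-butanoyl-6,8-dihydroxy-3,3-dimethyl-2H,5H-pyrano[2,3-b]chromene-2,4(3H)-dione (cyclic acyl ketene acetal, present as its lithium phenoxide, not isolated) | CCCC(=O)c1c(O)cc2OC3=C(Cc2c1O)C(=O)C(C)(C)C(=O)O3 | intermediate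
9 | 6-butanoyl-3-(2,2-dimethyl-3,5-dioxooctanoyl)-5,7-dihydroxy-3,4-dihydro-2H-chromen-2-one (present as its lithium salt, not isolated) | CCCC(=O)c1c(O)cc2OC(=O)C(Cc2c1O)C(=O)C(C)(C)C(=O)CC(=O)CCC | intermediate
10 | 2-butanoyl-6-[(3-butanoyl-2,4,6-trihydroxyphenyl)methyl]-3,5-dihydroxy-4,4-dimethylcyclohexa-2,5-dien-1-one | CCCC(=O)C1=C(O)C(C)(C)C(O)=C(Cc2c(O)cc(O)c(C(=O)CCC)c2O)C1=O | intermediate
11 | N,N,N',N'-tetramethylmethanediamine | CN(C)CN(C)C | starting material
12 | 1-{3,5-bis[(dimethylamino)methyl]-2,4,6-trihydroxyphenyl}butan-1-one | CCCC(=O)c1c(O)c(CN(C)C)c(O)c(CN(C)C)c1O | intermediate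
13 | 1-[3,5-bis({3-butanoyl-5-[(5-butanoyl-2,4-dihydroxy-3,3-dimethyl-6-oxocyclohexa-1,4-dien-1-yl)methyl]-2,4,6-trihydroxyphenyl}methyl)-2,4,6-trihydroxyphenyl]butan-1-one (CNP0188003.0; no stereocentre) | CCCC(=O)C1=C(O)C(C)(C)C(O)=C(Cc2c(O)c(Cc3c(O)c(Cc4c(O)c(CC5=C(O)C(C)(C)C(O)=C(C(=O)CCC)C5=O)c(O)c(C(=O)CCC)c4O)c(O)c(C(=O)CCC)c3O)c(O)c(C(=O)CCC)c2O)C1=O | target

**Step count**

Total steps: 5. Longest linear sequence: 4 steps (steps 1, 2, 3, 5); step 4 is a one-step branch from 3.

**Steps most likely to fail**

Step 3 (Proposed new method). What may go wrong:
- enolisation of the butanoyl ketone instead of the lactone;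
- O-acylation of the phenoxides or bridging of two molecules by the bifunctional acid chloride;
- attack of the ketone enolate at the ketene-acetal carbon instead of the acyl carbon;
- stalling of the final acyl transfer at O-acyl isomers.

The fallback uses known chemistry, sets out from 3 and comes back at 10. Compound 3 would be C-methylated twice at one ring carbon with MeI and NaOMe in MeOH (the classical dearomatising gem-dimethylation of acylphloroglucinols) to give 2-butanoyl-3,5-dihydroxy-4,4-dimethylcyclohexa-2,5-dien-1-one F1. Its one remaining ring CH would be aminomethylated with aminal 11 to give 2-butanoyl-6-[(dimethylamino)methyl]-3,5-dihydroxy-4,4-dimethylcyclohexa-2,5-dien-1-one F2. Heating F2 with an excess of 3 in 1,4-dioxane should eliminate HNMe2 and add the resulting methylene trione to a free ring carbon of 3, giving 10. In this fallback the filicinic ring is made from the aromatic ring and not closed from acyclic pieces.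

Step 5. What may go wrong: exchange of the methylene bridges by retro-Michael cleavage and re-addition under the warm, amine-containing conditions, and stopping after one of the two couplings. The fallback reverses the polarity of the bridge-forming step, sets out from 10 and comes back at 13. Dimer 10 would be aminomethylated at its single free ring-B carbon with 11 to give 2-butanoyl-6-({3-butanoyl-5-[(dimethylamino)methyl]-2,4,6-trihydroxyphenyl}methyl)-3,5-dihydroxy-4,4-dimethylcyclohexa-2,5-dien-1-one F3. Two equivalents of F3 would then be warmed with 0.5 equivalent of 3, whose two unhindered free ring carbons trap the quinone methide at lower temperature, to give 13.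

Step 2. What may go wrong: Friedel–Crafts acylation by acrylic acid (chromanone formation) instead of conjugate hydroarylation, a second annulation on the remaining ring carbon, and acid-induced loss of the butanoyl group. The fallback goes through the coumarin oxidation level, sets out from 3 and comes back at 5. Compound 3 would be condensed with ethyl propiolate and ZnCl2 at 100 °C (Pechmann-type coumarin synthesis) to give 6-butanoyl-5,7-dihydroxy-2H-chromen-2-one F4. Hydrogenation of the coumarin C3–C4 double bond of F4 over Pd/C (H2, 1 atm, EtOAc) should then give 5.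

**Further compounds**

F1 | step 3 | 2-butanoyl-3,5-dihydroxy-4,4-dimethylcyclohexa-2,5-dien-1-one | CCCC(=O)C1=C(O)C(C)(C)C(O)=CC1=O
F2 | step 3 | 2-butanoyl-6-[(dimethylamino)methyl]-3,5-dihydroxy-4,4-dimethylcyclohexa-2,5-dien-1-one | CCCC(=O)C1=C(O)C(C)(C)C(O)=C(CN(C)C)C1=O
F3 | step 5 | 2-butanoyl-6-({3-butanoyl-5-[(dimethylamino)methyl]-2,4,6-trihydroxyphenyl}methyl)-3,5-dihydroxy-4,4-dimethylcyclohexa-2,5-dien-1-one | CCCC(=O)C1=C(O)C(C)(C)C(O)=C(Cc2c(O)c(CN(C)C)c(O)c(C(=O)CCC)c2O)C1=O
F4 | step 2 | 6-butanoyl-5,7-dihydroxy-2H-chromen-2-one | CCCC(=O)c1c(O)cc2OC(=O)C=Cc2c1O
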